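The readings are simulated with made-up constants; noise was put on by code.

After the alder run has used up its G (0 % at 1.50 min), there is a leftover to account for. L holds 84.5 % of the charge, taking the mean of the last two readings, and the other 15.5 % is not in L. In the cedar run, with its larger charge, G reads 3 % at 1.50 min, L holds 50.0 %, and the leftover of 50.0 % is bigger.

common to all: J 86 mM (held)
- alder: G 0.10 M; run made earlier
- cedar: G 0.52 M; run made earlier
- violet: G 0.60 M; time 2.5 min
- green: G 0.40 M; time 2.5 min
- amber: G 0.30 M; time 2.5 min
- ochre: G 0.12 M; time 2.5 min
- blue: G 0.20 M; time 2.5 min

- alder (time / min: L / %, G / %): 0.333: 25, 29; 0.833: 68, 3; 1.50: 84, 0; 2.50: 85, 2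
- cedar (time / min: L / %, G / %): 0.333: 14, 36; 0.833: 42, 6; 1.50: 52, 3; 2.50: 48, 2

(readings scatter by 2 percentage points)

* the flasks put in order of amount of L, in percent of the G charged, best first, at 2.5 min (violet / green / amber / ochre / blue)
* the same order at 20 min (violet / green / amber / ochre / blue)
* the amount of L, in percent of the G charged of the flask you put first, at 2.5 min
* the amount of L, in percent of the G charged of the flask you put last, at 2.5 min

- the numbers in the tables scatter by 2 percentage points (one standard deviation)
- at the start none of J is in solution

Suppose the loss takes a second G and the way to L does not. Then the share lost over the share kept should grow in step with the charge, and dividing it by the charge should leave something nearly constant. Each run gives you that quotient independently: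

alder: 15.5 % ÷ (84.5 % × 0.10 M) = 1.83 L mol⁻¹

cedar: 50.0 % ÷ (50.0 % × 0.52 M) = 1.92 L mol⁻¹

The two come from different charges, yet they lie close, and the readings scatter by 2 percentage points, so you may freeze the quotient at their mean, 1.88 L mol⁻¹. Call this s, the loss number: share lost over share kept, per unit of charge. It works as a selectivity factor. Turned round, the share kept is one over (one plus s times the charge):

ochre: 81.6 %

violet: 47.0 %

In this reckoning the share kept falls as the charge rises, so your order runs from the smallest charge to the largest. Between the last two readings L goes from 84 % to 85 % in the alder run and from 52 % to 48 % in the cedar run, which you take as level given a scatter of 2 points, so you keep that order for the later time.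

The forecast gives ochre > blue > amber > green > violet at 2.5 min and ochre > blue > amber > green > violet at 20 min, with 83 % for ochre and 47 % for violet. Its ground is “Yield ≈ 1/(1+1.8[G]) fits both runs.” Those figures are its own, close to yours.

The flasks give ochre > blue > amber > green > violet at 2.5 min and ochre > blue > amber > green > violet at 20 min, with 83.4 % for ochre and 49.1 % for violet.

    G + X → E (k = 1.40 L mol⁻¹ s⁻¹)
    E → L (k = 0.0570 s⁻¹)
    G + E → Z (k = 0.200 L mol⁻¹ s⁻¹)
    X → D (k = 0.300 s⁻¹)
    J ⇌ X, rate k5*(csat - [X]) (kL = 0.390 s⁻¹)

Violet's result, put through the same quotient, gives 1.73 L mol⁻¹. Now carry the frozen 1.88 L mol⁻¹ from the two runs to a neighbouring flask, which is ochre's recipe with 0.20 M of G in place of 0.12 M. The share kept comes to 72.7 %. That neighbour reads L 74.9 % at 2.50 min, with Z at 25.0 % of the G charged.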